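**Strategy.** The drimane core (drimane numbering; C11 is the OCH2 on C9) has its C11 carbon and C1 on the same face of ring B across the C9–C10 bond, and its C7=C8 alkene lies where a cyclohexene-forming cycloaddition leaves a double bond. Ring B is therefore cut at C9–C10 and C5–C6. A catalytic enantioselective intramolecular Diels–Alder reaction of ester 9, in which a C11–O–C1(=O) ester links a (Z)-diene (C6 to C9) to an (E)-2-methylenoate (C5=C10), should form ring B, a cis-fused γ-lactone and the stereocentres C5, C9 and C10 at once. The lactone later releases C11–OH and a C1 aldehyde that closes ring A by aldol condensation onto the C3 methyl ketone, carried unprotected.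

Key step: step 6

Remarks on the chemistry (drimane numbering is used for positions throughout):
- Sense of induction: the diphenylprolinol-derived catalyst is used as the enantiomer that delivers the (3aR,7S,7aS) adduct 10.
- Precursor design: the C3 ketone is left free in 9, because a ketal would be ionised by the triflimide-activated boron acid and would sequester it, whereas a hindered ketone only competes reversibly for the catalyst.
- After the key step: C11–OH is silylated before ring A is closed, because a free C11 hydroxyl lies cis to C1 and would add to the C1=C2 enone (oxa-Michael) to re-form the five-membered ether ring.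

Step 1
Reactants: 1 ethyl 2,2-dimethyl-3-oxobutanoate
Product: 2 2,2-dimethylbutane-1,3-diol (racemic)
Conditions: LiAlH4, THF, 0 °C → reflux; aqueous NaOH work-up
Reagents that add atoms: none
Why: Hydride reduction with LiAlH4 takes both the ester and the ketone to the alcohol level, so the ketone needs no protecting group on the way to the aldehyde; the racemic carbinol centre is erased in step 2.

Step 2
Reactants: 2 2,2-dimethylbutane-1,3-diol; 3 ethyl 2-(triphenylphosphoranylidene)propanoate
Product: 5 ethyl (E)-2,4,4-trimethyl-5-oxohex-2-enoate, via keto aldehyde 4 (not isolated)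
Conditions: Dess–Martin periodinane (2.4 equiv), pyridine, CH2Cl2, 0 °C → rt; then 3 (1.3 equiv), rt → 40 °C
Reagents that add atoms: none
Why: Dess–Martin oxidation of both hydroxyls gives the volatile keto aldehyde, whose aldehyde has no α-hydrogen, and the stabilised ylide then undergoes Wittig olefination at the aldehyde only (hindered ketones are spared) with the E selectivity typical of 2-substituted ester ylides; no stereocentre is formed.

Step 3
Reactants: 5 ethyl (E)-2,4,4-trimethyl-5-oxohex-2-enoate
Product: 6 (E)-2,4,4-trimethyl-5-oxohex-2-enoic acid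
Conditions: LiOH·H2O, THF/MeOH/H2O, 40 °C; then 1 M HCl to pH 3
Reagents that add atoms: lithium hydroxide, [Li+].[OH-]
Why: Saponification of the ethyl ester; the γ-carbon is quaternary, so the enoate can neither deconjugate nor isomerise, and the E alkene keeps the ketone enolate away from the carboxyl carbon.

Step 4
Reactants: 7 (Z)-3-methylpent-2-en-4-yn-1-ol
Product: 8 (Z)-3-methylpenta-2,4-dien-1-ol
Conditions: H2 (1 atm, stopped at 1 equiv), Pd/CaCO3 poisoned with Pb(OAc)2, quinoline, pentane/Et2O, 0 °C
Reagents that add atoms: none
Why: Lindlar-type semihydrogenation of the terminal alkyne over lead-poisoned palladium should stop at the vinyl group and leaves the Z geometry of the trisubstituted alkene untouched.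

Step 5
Reactants: 6 (E)-2,4,4-trimethyl-5-oxohex-2-enoic acid; 8 (Z)-3-methylpenta-2,4-dien-1-ol
Product: 9 (Z)-3-methylpenta-2,4-dien-1-yl (E)-2,4,4-trimethyl-5-oxohex-2-enoate
Conditions: DCC, 4-(dimethylamino)pyridine (10 mol%), CH2Cl2, 0 °C → rt
Reagents that add atoms: none
Why: Steglich esterification joins acid and primary allylic alcohol at or below room temperature without acid, so the Z diene is neither isomerised nor rearranged and both alkene geometries are carried into the triene ester.

Step 6
Reactants: 9 (Z)-3-methylpenta-2,4-dien-1-yl (E)-2,4,4-trimethyl-5-oxohex-2-enoate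
Product: 10 (3aR,7S,7aS)-4,7a-dimethyl-7-(2-methyl-3-oxobutan-2-yl)-3a,6,7,7a-tetrahydroisobenzofuran-1(3H)-one
Conditions: 1-(2-methylphenyl)-3,3-diphenyltetrahydro-1H,3H-pyrrolo[1,2-c][1,3,2]oxazaborole (25 mol%, enantiomer chosen for adduct 10), HNTf2 (20 mol%), CH2Cl2 (0.05 M), −78 → −20 °C; Et3N quench
Reagents that add atoms: none
Why: Proposed new method: the cationic boron centre binds the ester carbonyl of 9 and lowers the enoate LUMO, so that the tethered diene C6=C7–C8=C9 adds suprafacially across C10=C5 in a concerted but asynchronous [4+2] cycloaddition (C5–C6 bonding in advance); the closest known reaction types are the thermal intramolecular Diels–Alder reaction of dienyl 2-alkenoates and the oxazaborolidinium-catalysed intermolecular Diels–Alder reaction of 2-alkenoates, but a catalysed enantioselective version through an ester tether, with a 2-methyl enoate that lacks the α-hydrogen usually invoked to organise the complex, has not been shown. Ring B closes as the six-membered cycloadduct ring, and the γ-lactone closes as the five-membered ring completed by the new C9–C10 bond across the three-atom tether C11–O–C1, with the ester in its lactone-like E rotamer and the tether carbonyl exo to the diene. The relative configuration at C5 and C10 is fixed by the E enoate (C4 and the C10 methyl end up cis on ring B, so H-5 is trans to that methyl), and that at C9 by the Z diene, whose inward-pointing C11 can reach C1 only in the cis-fused arrangement (C11 cis to C1, trans to the C10 methyl). The absolute configuration is set by the catalyst alone, whose aryl groups should shield one face of the bound enoate. The step needs facial selectivity and must outrun ionisation of the pentadienyl C11–O bond, which is why it is run cold with slightly less HNTf2 than oxazaborolidine; the gem-dimethyl group on C4 biases the chain toward the reactive folded conformation, and the hindered C3 ketone can only bind the catalyst reversibly.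

Step 7
Reactants: 10 keto lactone
Product: 11 3-[(1R,5R,6S)-5,6-bis(hydroxymethyl)-4,6-dimethylcyclohex-3-en-1-yl]-3-methylbutan-2-ol (both carbinol epimers)
Conditions: LiAlH4, THF, 0 °C → rt; aqueous NaOH work-up
Reagents that add atoms: none
Why: LiAlH4 reduction opens the lactone to the C1/C11 diol and also reduces the C3 ketone (the carbinol epimers converge in step 9); C5, C9 and C10 are not α to any carbonyl and are untouched.

Step 8
Reactants: 11 triol
Product: 12 3-[(1R,5R,6S)-6-(hydroxymethyl)-4,6-dimethyl-5-({[tri(propan-2-yl)silyl]oxy}methyl)cyclohex-3-en-1-yl]-3-methylbutan-2-ol (both carbinol epimers)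
Conditions: TIPSCl (1.1 equiv), imidazole, DMF, 0 °C → rt
Reagents that add atoms: chlorotri(propan-2-yl)silane (TIPSCl), CC(C)[Si](Cl)(C(C)C)C(C)C
Why: Silyl ether formation with the bulky chlorosilane should take place at the C11 hydroxyl, the only primary alcohol that is not neopentyl, and masks the oxygen that would otherwise add to C1 of the enone of step 10.

Step 9
Reactants: 12 C11 silyl ether diol
Product: 13 (1S,2R,6R)-1,3-dimethyl-6-(2-methyl-3-oxobutan-2-yl)-2-({[tri(propan-2-yl)silyl]oxy}methyl)cyclohex-3-ene-1-carbaldehyde
Conditions: Dess–Martin periodinane (3 equiv), pyridine, CH2Cl2, rt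
Reagents that add atoms: none
Why: Dess–Martin oxidation turns the neopentyl C1 alcohol into the aldehyde and the C3 carbinol into the methyl ketone in one operation; neither carbonyl can epimerise a stereocentre because C4 and C10 are quaternary.

Step 10
Reactants: 13 keto aldehyde
Product: 15 (5R,9R,10S)-11-{[tri(propan-2-yl)silyl]oxy}drima-1,7-dien-3-one (9-epi-drimane: H-5 α, H-9 β, C10 methyl β), via ketol 14 (not isolated)
Conditions: KOH, MeOH, rt → 50 °C
Reagents that add atoms: none
Why: Intramolecular aldol condensation: the only enolisable position (C2, the methyl of the C3 ketone) adds to the C1 aldehyde in a six-membered closure that gives trans-fused ring A (the two chains are trans-diequatorial on ring B), and E1cB loss of water gives the C1=C2 enone, so no stereocentre remains at C1.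

Step 11
Reactants: 15 silyl ether enone
Product: 17 (5R,9R,10S)-11-{[tri(propan-2-yl)silyl]oxy}drim-7-en-3-one, via lithium enolate 16 (not isolated)
Conditions: Li (3 equiv), t-BuOH (1 equiv), NH3(l)/THF, −78 °C; then isoprene, NH4Cl
Reagents that add atoms: none
Why: Dissolving-metal (Birch-type) reduction of the enone stops at the lithium enolate, which is protonated to the saturated ketone on quench; electron transfer is insensitive to the crowding at C1 (C10 methyl on one face, axial C11 group on the other) and spares the isolated C7=C8 alkene and the silyl ether, and no stereocentre is created because C1 and C2 become CH2.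

Step 12
Reactants: 17 silyl ether ketone
Product: 18 (5R,9R,10S)-11-hydroxydrim-7-en-3-one (9-epi), i.e. (4aS,5R,8aR)-5-(hydroxymethyl)-1,1,4a,6-tetramethyl-3,4,4a,5,8,8a-hexahydronaphthalen-2(1H)-one
Conditions: Bu4NF, THF, 0 °C → rt
Reagents that add atoms: none
Why: Fluoride-mediated desilylation frees C11–OH only after the enone has gone, so the alkoxide has no acceptor to add to; no stereocentre is α to the ketone, so the basic fluoride cannot epimerise anything.

Step 13
Reactants: 18 (5R,9R,10S)-11-hydroxydrim-7-en-3-one; 19 isofraxidin (7-hydroxy-6,8-dimethoxy-2H-chromen-2-one)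
Product: 20 7-{[(1R,4aR,8aS)-2,5,5,8a-tetramethyl-6-oxo-1,4,4a,5,6,7,8,8a-octahydronaphthalen-1-yl]methoxy}-6,8-dimethoxy-2H-chromen-2-one (CNP0127079.1)
Conditions: PPh3, DIAD, THF, 0 °C → rt
Reagents that add atoms: none
Why: Mitsunobu etherification: the acidic 7-hydroxycoumarin displaces the oxyphosphonium group at the primary, non-stereogenic C11 by SN2, while the ketone, the trisubstituted alkene and the coumarin lactone are inert to the redox couple.

**Compound list**
1 | ethyl 2,2-dimethyl-3-oxobutanoate | CCOC(=O)C(C)(C)C(C)=O | starting material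
2 | 2,2-dimethylbutane-1,3-diol (racemic) | CC(O)C(C)(C)CO | intermediate
3 | ethyl 2-(triphenylphosphoranylidene)propanoate | CCOC(=O)C(C)=P(c1ccccc1)(c1ccccc1)c1ccccc1 | starting material
4 | 2,2-dimethyl-3-oxobutanal (formed in the flask) | CC(=O)C(C)(C)C=O | intermediate
5 | ethyl (E)-2,4,4-trimethyl-5-oxohex-2-enoate | CCOC(=O)/C(C)=C/C(C)(C)C(C)=O | intermediate
6 | (E)-2,4,4-trimethyl-5-oxohex-2-enoic acid | OC(=O)/C(C)=C/C(C)(C)C(C)=O | intermediate
7 | (Z)-3-methylpent-2-en-4-yn-1-ol | C#C/C(C)=C\CO | starting material
8 | (Z)-3-methylpenta-2,4-dien-1-ol | C=C/C(C)=C\CO | intermediate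
9 | (Z)-3-methylpenta-2,4-dien-1-yl (E)-2,4,4-trimethyl-5-oxohex-2-enoate (key-step precursor) | C=C/C(C)=C\COC(=O)/C(C)=C/C(C)(C)C(C)=O | intermediate
10 | (3aR,7S,7aS)-4,7a-dimethyl-7-(2-methyl-3-oxobutan-2-yl)-3a,6,7,7a-tetrahydroisobenzofuran-1(3H)-one (cis-fused γ-lactone, key-step product) | O=C1OC[C@@H]2C(C)=CC[C@@H](C(C)(C)C(C)=O)[C@]12C | intermediate
11 | 3-[(1R,5R,6S)-5,6-bis(hydroxymethyl)-4,6-dimethylcyclohex-3-en-1-yl]-3-methylbutan-2-ol (carbinol epimers) | OC[C@@H]1C(C)=CC[C@@H](C(C)(C)C(C)O)[C@]1(C)CO | intermediate
12 | 3-[(1R,5R,6S)-6-(hydroxymethyl)-4,6-dimethyl-5-({[tri(propan-2-yl)silyl]oxy}methyl)cyclohex-3-en-1-yl]-3-methylbutan-2-ol (carbinol epimers) | CC(C)[Si](OC[C@@H]1C(C)=CC[C@@H](C(C)(C)C(C)O)[C@]1(C)CO)(C(C)C)C(C)C | intermediate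
13 | (1S,2R,6R)-1,3-dimethyl-6-(2-methyl-3-oxobutan-2-yl)-2-({[tri(propan-2-yl)silyl]oxy}methyl)cyclohex-3-ene-1-carbaldehyde | CC(C)[Si](OC[C@@H]1C(C)=CC[C@@H](C(C)(C)C(C)=O)[C@]1(C)C=O)(C(C)C)C(C)C | intermediate
14 | (5R,9R,10S)-1-hydroxy-11-{[tri(propan-2-yl)silyl]oxy}drim-7-en-3-one (C1 epimers, formed in the flask) | CC(C)[Si](OC[C@@H]1C(C)=CC[C@H]2C(C)(C)C(=O)CC(O)[C@]12C)(C(C)C)C(C)C | intermediate
15 | (5R,9R,10S)-11-{[tri(propan-2-yl)silyl]oxy}drima-1,7-dien-3-one | CC(C)[Si](OC[C@@H]1C(C)=CC[C@H]2C(C)(C)C(=O)C=C[C@]12C)(C(C)C)C(C)C | intermediate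
16 | lithium (5R,9R,10S)-11-{[tri(propan-2-yl)silyl]oxy}drima-2,7-dien-3-olate (formed in the flask) | [Li+].CC(C)[Si](OC[C@@H]1C(C)=CC[C@H]2C(C)(C)C([O-])=CC[C@]12C)(C(C)C)C(C)C | intermediate
17 | (5R,9R,10S)-11-{[tri(propan-2-yl)silyl]oxy}drim-7-en-3-one | CC(C)[Si](OC[C@@H]1C(C)=CC[C@H]2C(C)(C)C(=O)CC[C@]12C)(C(C)C)C(C)C | intermediate
18 | (5R,9R,10S)-11-hydroxydrim-7-en-3-one (9-epi; H-5 α, H-9 β, C10 methyl β) | OC[C@@H]1C(C)=CC[C@H]2C(C)(C)C(=O)CC[C@]12C | intermediate
19 | isofraxidin (7-hydroxy-6,8-dimethoxy-2H-chromen-2-one) | COc1cc2ccc(=O)oc2c(OC)c1O | starting material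
20 | 7-{[(1R,4aR,8aS)-2,5,5,8a-tetramethyl-6-oxo-1,4,4a,5,6,7,8,8a-octahydronaphthalen-1-yl]methoxy}-6,8-dimethoxy-2H-chromen-2-one | COc1cc2ccc(=O)oc2c(OC)c1OC[C@@H]1C(C)=CC[C@H]2C(C)(C)C(=O)CC[C@]12C | target

**Count.** Total: 13 steps. Longest linear sequence: 12 steps (steps 1–3 and 5–13, from 1 to 20); step 4 is a one-step branch.

**Steps most likely to fail**

Step 6. The cationic boron acid may ionise the pentadienyl C11–O bond instead of activating the enoate, may be tied up by the ketone, may trigger acid-induced alkene migration or carbonyl-ene closure in the adduct, or may give poor facial selectivity. The fallback uses known chemistry and sets out from 9: a thermal intramolecular Diels–Alder reaction (1,2-dichlorobenzene, 2,6-di-tert-butyl-4-methylphenol, 180 °C, high dilution, sealed tube) should give, with the same geometry-enforced relative configuration, the racemic keto lactone F1. Its enantiomers are then separated by preparative chromatography on a chiral stationary phase (cellulose tris(3,5-dimethylphenylcarbamate)), which returns the route to 10.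

Step 13. Substitution at the β-branched, axial C11 by a doubly ortho-substituted phenoxide may be too slow, so that elimination toward the C9=C11 diene or capture of the oxyphosphonium species by the hydrazide takes over. The fallback sets out from 18: triflation (Tf2O, 2,6-lutidine, CH2Cl2, −78 °C) gives the primary triflate F5, which is used cold in a Williamson ether synthesis with the caesium phenoxide of 19 (Cs2CO3, MeCN, −20 °C → rt), arriving at 20.

Step 8. Silylation may lose regiocontrol (reaction at the C1 hydroxyl, or twice). The fallback sets out from 10 and fixes the regiochemistry through the lactone: aminolysis (MeNH(OMe)·HCl, AlMe3, CH2Cl2, 0 °C → rt) opens the lactone to the hydroxy Weinreb amide F2, whose only hydroxyl is C11–OH. Silylation (TIPSOTf, 2,6-lutidine, CH2Cl2, −78 °C) gives the silyl ether amide F3. LiAlH4 (THF, 0 °C) then reduces amide and ketone to the hydroxy aldehyde F4, which exists largely as its six-membered lactol and is reduced without purification (NaBH4, MeOH, 0 °C) to rejoin the route at 12.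

**Further compounds**
F1 | step 6 | racemic keto lactone (racemate of 10, both enantiomers shown) | O=C1OC[C@@H]2C(C)=CC[C@@H](C(C)(C)C(C)=O)[C@]12C.O=C1OC[C@H]2C(C)=CC[C@H](C(C)(C)C(C)=O)[C@@]12C
F2 | step 8 | (1S,2R,6S)-2-(hydroxymethyl)-N-methoxy-N,1,3-trimethyl-6-(2-methyl-3-oxobutan-2-yl)cyclohex-3-ene-1-carboxamide | OC[C@@H]1C(C)=CC[C@@H](C(C)(C)C(C)=O)[C@]1(C)C(=O)N(C)OC
F3 | step 8 | tri(propan-2-yl)silyl ether of F2 at the CH2OH group | CC(C)[Si](OC[C@@H]1C(C)=CC[C@@H](C(C)(C)C(C)=O)[C@]1(C)C(=O)N(C)OC)(C(C)C)C(C)C
F4 | step 8 | (1S,2R,6S)-6-(3-hydroxy-3-methylbutan-2-yl type side chain: 3-hydroxy-2-methylbutan-2-yl)-1,3-dimethyl-2-({[tri(propan-2-yl)silyl]oxy}methyl)cyclohex-3-ene-1-carbaldehyde (carbinol epimers, in equilibrium with the lactol) | CC(C)[Si](OC[C@@H]1C(C)=CC[C@@H](C(C)(C)C(C)O)[C@]1(C)C=O)(C(C)C)C(C)C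
F5 | step 13 | trifluoromethanesulfonate of 18 at C11 | O=S(=O)(OC[C@@H]1C(C)=CC[C@H]2C(C)(C)C(=O)CC[C@]12C)C(F)(F)F
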